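**Retrosynthetic overview**
1. Target 26 ⇐ diol 25 ⇐ bis-TBS tricycle 24 (acetylation and desilylation come last).
2. Key disconnection in the azonane: the N–CH2 carbon α to the formamide nitrogen (a latent N-formyl-N-methyleneiminium carbon) is cut from the adjacent ring CH2, which is the γ-carbon of the exocyclic enone on the cyclopentanone (nucleophilic through its 2-silyloxydiene). Removing the N–CH2 carbon as formaldehyde gives the bicyclic formamide ethylidene ketone 20.
3. 20 ⇐ hydrindenone 12: Cu-catalysed conjugate addition of a 3-aminopropyl Grignard reagent (quaternary carbon, cis-hydrindane), then aldol/elimination with acetaldehyde at the regiodefined enolate carbon.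
4. 12 ⇐ 1,7-enyne 10 by Pauson–Khand reaction (cyclohexane and cyclopentenone formed together; ring-fusion CH relayed from the syn-1,3-bis(silyloxy) unit).
5. 10 ⇐ (R)-mevalonolactone (tertiary carbinol bought; propargylic carbinol by Ru-catalysed transfer hydrogenation). Ring order: six- and five-membered carbocycles first, azonane last.

Key step: step 12

Remark: the ethylidene group of 20 is drawn E, but either isomer serves because the geometry is erased in step 12; the sense of induction in step 6 is assigned by analogy with simple alkynyl ketones.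

**Step 1**
Reactants: 1 (R)-mevalonolactone
Product: 2 (4R)-4-methyloxane-2,4-diol (lactol)
Conditions: DIBAL-H (2.2 equiv), CH2Cl2, −78 °C; Rochelle salt
Reagents that add atoms: none
Why: DIBAL-H partial reduction of a δ-lactone stops at the lactol because the tetrahedral aluminium alkoxide is stable at −78 °C, and the tertiary carbinol centre is not touched.

**Step 2**
Reactants: 2 lactol
Product: 3 (S)-3-methylhex-5-ene-1,3-diol
Conditions: Ph3PCH3Br, KOt-Bu, THF, 0 °C → rt
Reagents that add atoms: methyltriphenylphosphonium bromide, C[P+](c1ccccc1)(c1ccccc1)c1ccccc1.[Br-]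
Why: Wittig methylenation of the open hydroxy-aldehyde form of the lactol (as with 2-deoxy sugar lactols) should turn the former carboxyl arm into the allyl group, with excess ylide covering the two OH groups.

**Step 3**
Reactants: 3 diol
Product: 4 (S)-3-hydroxy-3-methylhex-5-enal
Conditions: TEMPO (10 mol%), PhI(OAc)2, CH2Cl2, rt; used crude
Reagents that add atoms: none
Why: TEMPO/PhI(OAc)2 oxidation is selective for the primary alcohol and cannot oxidise the tertiary one.

**Step 4**
Reactants: 4 aldehyde; 5 lithium (trimethylsilyl)acetylide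
Product: 6 (5S)-5-methyl-1-(trimethylsilyl)oct-7-en-1-yne-3,5-diol (mixture of C-3 epimers)
Conditions: 5 (2.2 equiv), THF, −78 °C; NH4Cl (aq)
Reagents that add atoms: none
Why: 1,2-addition of a lithium acetylide to the aldehyde (one equivalent is spent on the tertiary OH); the new carbinol centre forms without control and is corrected in steps 5 and 6.

**Step 5**
Reactants: 6 alkynyl diol
Product: 7 (S)-5-hydroxy-5-methyl-1-(trimethylsilyl)oct-7-en-1-yn-3-one
Conditions: MnO2 (activated), CH2Cl2, rt
Reagents that add atoms: none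
Why: MnO2 oxidises only the propargylic alcohol, under neutral conditions that should spare the β-hydroxy ynone from retro-aldol cleavage.

**Step 6**
Reactants: 7 ynone
Product: 9 (3S,5S)-5-methyloct-7-en-1-yne-3,5-diol, via C-silyl syn-diol 8 (not isolated)
Conditions: Ru[(S,S)-TsDPEN](p-cymene) (1 mol%, preformed amido complex, no base), i-PrOH, rt; then K2CO3, MeOH, rt
Reagents that add atoms: none
Why: Noyori asymmetric transfer hydrogenation of an alkynyl ketone should set the (S)-propargylic carbinol under catalyst control (the alkynyl group plays the role of the aryl group), syn to the tertiary OH; K2CO3/MeOH then removes the C-silyl group.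

**Step 7**
Reactants: 9 enyne diol
Product: 10 (3S,5S)-3,5-bis(tert-butyldimethylsilyloxy)-5-methyloct-7-en-1-yne
Conditions: TBSOTf, 2,6-lutidine, CH2Cl2, 0 °C → rt
Reagents that add atoms: tert-butyldimethylsilyl triflate, CC(C)(C)[Si](C)(C)OS(=O)(=O)C(F)(F)F
Why: Silyl triflate with 2,6-lutidine silylates both the secondary propargylic and the hindered tertiary alcohol.

**Step 8**
Reactants: 10 enyne
Product: 12 (4S,6S,7aS)-4,6-bis(tert-butyldimethylsilyloxy)-6-methyl-1,4,5,6,7,7a-hexahydro-2H-inden-2-one, via alkyne–hexacarbonyldicobalt complex 11 (not isolated)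
Conditions: Co2(CO)8, CH2Cl2, rt; then NMO, 0 °C → rt
Reagents that add atoms: dicobalt octacarbonyl (source of CO), O=C=[Co](=C=O)(=C=O)(=C=O)[Co](=C=O)(=C=O)(=C=O)=C=O
Why: Intramolecular Pauson–Khand reaction of a silyloxy-substituted 1,7-enyne; the ring-fusion CH should be set by substrate control through a chair-like tether with both silyloxy groups equatorial and the methyl group axial, which places the ring-fusion hydrogen trans to both OTBS groups.

**Step 9**
Reactants: 12 enone; 13 1-(3-bromopropyl)-2,2,5,5-tetramethyl-1-aza-2,5-disilacyclopentane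
Product: 15 (3aS,4S,6S,7aS)-4,6-bis(tert-butyldimethylsilyloxy)-6-methyl-3a-[3-(2,2,5,5-tetramethyl-1-aza-2,5-disilacyclopentan-1-yl)propyl]-2-(trimethylsilyloxy)-3a,4,5,6,7,7a-hexahydro-1H-indene (cis-fused), via Grignard reagent 14 (not isolated)
Conditions: 13, Mg, THF; then CuBr·SMe2 (20 mol%), TMSCl, DMPU, THF, −78 → −40 °C; Et3N, cold NaHCO3 work-up
Reagents that add atoms: chlorotrimethylsilane, C[Si](C)(C)Cl
Why: Copper-catalysed, TMSCl-accelerated conjugate addition of a Grignard reagent to the β,β-disubstituted enone creates the quaternary carbon; attack should come from the face that carries the ring-fusion hydrogen and is anti to the adjacent silyloxy group (cis-hydrindane), and the enolate is trapped regiospecifically as the silyl enol ether.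

**Step 10**
Reactants: 15 silyl enol ether; 16 acetaldehyde
Product: 18 (3aS,4S,6S,7aS)-3a-(3-aminopropyl)-4,6-bis(tert-butyldimethylsilyloxy)-3-(1-hydroxyethyl)-6-methyloctahydro-2H-inden-2-one (epimer mixture at the two new centres), via N-disilyl aldol 17 (not isolated)
Conditions: CH3CHO, BF3·OEt2, CH2Cl2, −78 °C; then 1 M HCl, THF, 0 °C; volatiles removed, NaHCO3
Reagents that add atoms: none
Why: Mukaiyama aldol addition of the regiodefined silyl enol ether to acetaldehyde places the two-carbon unit on the hindered α-carbon (the two new centres are destroyed in step 11), and the acidic work-up cleaves the N,N-disilyl (stabase) group to the primary amine.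

**Step 11**
Reactants: 18 amino aldol
Product: 20 N-{3-[(3aS,4S,6S,7aS)-4,6-bis(tert-butyldimethylsilyloxy)-3-ethylidene-6-methyl-2-oxooctahydro-3aH-inden-3a-yl]propyl}formamide, via N,O-diformyl aldol 19 (not isolated)
Conditions: HCO2Ac, pyridine, CH2Cl2, 0 °C → rt; then DBU, rt
Reagents that add atoms: acetic formic anhydride, CC(=O)OC=O
Why: Acetic formic anhydride formylates the amine and the aldol hydroxyl, and DBU then expels formate by E1cB elimination to give the conjugated ethylidene ketone.

**Step 12**
Reactants: 20 formamide ethylidene ketone; 21 paraformaldehyde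
Product: 24 bis-TBS ether of the tricyclic N-formyl azonane enone (the target with OTBS in place of both OAc groups), via N-chloromethyl formamide 22 (not isolated), via silyloxydiene N-formyliminium triflate 23 (not isolated)
Conditions: (CH2O)n, TMSCl, CH2Cl2, rt; evaporate; then i-Pr2NEt, TMSOTf (slow addition), CH2Cl2 (2 mM), −78 → 0 °C; NaHCO3 (aq)
Reagents that add atoms: none
Why: Proposed new method: (CH2O)n/TMSCl turns the secondary formamide into the N-chloromethyl formamide 22; TMSOTf then abstracts chloride to give the N-formyl-N-methyleneiminium ion while TMSOTf/i-Pr2NEt enolises the ethylidene ketone through its O-silyl oxocarbenium ion at the γ-methyl group to the 2-silyloxy-1,3-diene (23), whose terminal CH2 attacks the iminium carbon and, after loss of the silyl group on work-up, leaves the conjugated enone. The closest known reaction types are the one-pot silyl triflate/amine enol silane formation–Mukaiyama–Mannich addition to N,O-acetals and the vinylogous Mukaiyama–Mannich addition of silyloxydienes to N-acyliminium ions; what is new is the use of this manifold, with formaldehyde stitched in, to close a medium ring. The azonane closes in a 9-endo-trig mode (the N=CH2 bond and the reacting diene C=C both end up inside the new ring), fused to the cyclopentanone through the existing bond between the quaternary carbon and the enone α-carbon. No stereocentre is created; the geometry of the new trisubstituted enone C=C (ring CH2 cis to the quaternary carbon, trans to C=O) is dictated by the three-carbon tether, which can reach the diene terminus only in the s-trans rotamer. The step needs γ- over α-attack, γ- over α′-enolisation and cyclisation over oligomerisation: the α-carbon is fully substituted and flanked by the quaternary centre, silyl triflate/amine enolisation of an enone should favour the linear dienol silane (an α′-enol silane reverts through i-Pr2NEt·HOTf and could only close a bridged bicyclo[5.2.1] ring), and the reaction is run at 2 mM with slow addition of TMSOTf.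

**Step 13**
Reactants: 24 bis-TBS tricycle
Product: 25 tricyclic N-formyl azonane enone diol (the target with OH in place of both OAc groups)
Conditions: 48% aq. HF, MeCN, rt
Reagents that add atoms: none
Why: Fluoride-mediated desilylation should cleave both TBS ethers; the enone and the tertiary formamide are stable to HF and no β-leaving group is present.

**Step 14**
Reactants: 25 diol
Product: 26 target diacetate (CNP0137427.1)
Conditions: Ac2O, Sc(OTf)3 (5 mol%), MeCN, −20 → 0 °C
Reagents that add atoms: acetic anhydride, CC(=O)OC(C)=O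
Why: Sc(OTf)3-catalysed acetylation with Ac2O at low temperature should esterify the secondary and the hindered tertiary alcohol without elimination and without touching any stereocentre.

**Compound list**
1 | (R)-mevalonolactone [(4R)-4-hydroxy-4-methyloxan-2-one] | C[C@@]1(O)CCOC(=O)C1 | starting material
2 | (4R)-4-methyloxane-2,4-diol (lactol, anomer mixture) | C[C@@]1(O)CCOC(O)C1 | intermediate
3 | (S)-3-methylhex-5-ene-1,3-diol | OCC[C@@](C)(O)CC=C | intermediate
4 | (S)-3-hydroxy-3-methylhex-5-enal | O=CC[C@@](C)(O)CC=C | intermediate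
5 | lithium (trimethylsilyl)acetylide | [Li+].[C-]#C[Si](C)(C)C | starting material
6 | (5S)-5-methyl-1-(trimethylsilyl)oct-7-en-1-yne-3,5-diol (C-3 epimers) | C[Si](C)(C)C#CC(O)C[C@@](C)(O)CC=C | intermediate
7 | (S)-5-hydroxy-5-methyl-1-(trimethylsilyl)oct-7-en-1-yn-3-one | C[Si](C)(C)C#CC(=O)C[C@@](C)(O)CC=C | intermediate
8 | (3S,5S)-5-methyl-1-(trimethylsilyl)oct-7-en-1-yne-3,5-diol | C[Si](C)(C)C#C[C@@H](O)C[C@@](C)(O)CC=C | intermediate
9 | (3S,5S)-5-methyloct-7-en-1-yne-3,5-diol | C#C[C@@H](O)C[C@@](C)(O)CC=C | intermediate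
10 | (3S,5S)-3,5-bis(tert-butyldimethylsilyloxy)-5-methyloct-7-en-1-yne | C#C[C@@H](O[Si](C)(C)C(C)(C)C)C[C@@](C)(O[Si](C)(C)C(C)(C)C)CC=C | intermediate
11 | μ-alkyne hexacarbonyldicobalt complex of 10 | C=CC[C@](C)(O[Si](C)(C)C(C)(C)C)C[C@H](O[Si](C)(C)C(C)(C)C)C12C3([H])[Co]1(=C=O)(=C=O)(=C=O)[Co]23(=C=O)(=C=O)=C=O | intermediate
12 | (4S,6S,7aS)-4,6-bis(tert-butyldimethylsilyloxy)-6-methyl-1,4,5,6,7,7a-hexahydro-2H-inden-2-one | O=C1C[C@@H]2C[C@](C)(O[Si](C)(C)C(C)(C)C)C[C@H](O[Si](C)(C)C(C)(C)C)C2=C1 | intermediate
13 | 1-(3-bromopropyl)-2,2,5,5-tetramethyl-1-aza-2,5-disilacyclopentane | BrCCCN1[Si](C)(C)CC[Si]1(C)C | starting material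
14 | [3-(2,2,5,5-tetramethyl-1-aza-2,5-disilacyclopentan-1-yl)propyl]magnesium bromide | Br[Mg]CCCN1[Si](C)(C)CC[Si]1(C)C | intermediate
15 | cis-fused trimethylsilyl enol ether with angular N-disilyl-aminopropyl chain (3aS,4S,6S,7aS) | C[Si](C)(C)OC1=C[C@@]2(CCCN3[Si](C)(C)CC[Si]3(C)C)[C@@H](O[Si](C)(C)C(C)(C)C)C[C@@](C)(O[Si](C)(C)C(C)(C)C)C[C@H]2C1 | intermediate
16 | acetaldehyde | CC=O | starting material
17 | N-disilyl-protected aldol (3-(1-hydroxyethyl) ketone) | CC(O)C1C(=O)C[C@@H]2C[C@](C)(O[Si](C)(C)C(C)(C)C)C[C@H](O[Si](C)(C)C(C)(C)C)[C@]12CCCN1[Si](C)(C)CC[Si]1(C)C | intermediate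
18 | (3aS,4S,6S,7aS)-3a-(3-aminopropyl)-4,6-bis(tert-butyldimethylsilyloxy)-3-(1-hydroxyethyl)-6-methyloctahydro-2H-inden-2-one | CC(O)C1C(=O)C[C@@H]2C[C@](C)(O[Si](C)(C)C(C)(C)C)C[C@H](O[Si](C)(C)C(C)(C)C)[C@]12CCCN | intermediate
19 | N-formyl, O-formyl derivative of 18 | CC(OC=O)C1C(=O)C[C@@H]2C[C@](C)(O[Si](C)(C)C(C)(C)C)C[C@H](O[Si](C)(C)C(C)(C)C)[C@]12CCCNC=O | intermediate
20 | N-{3-[(3aS,4S,6S,7aS)-4,6-bis(tert-butyldimethylsilyloxy)-3-ethylidene-6-methyl-2-oxooctahydro-3aH-inden-3a-yl]propyl}formamide | C/C=C1/C(=O)C[C@@H]2C[C@](C)(O[Si](C)(C)C(C)(C)C)C[C@H](O[Si](C)(C)C(C)(C)C)[C@]12CCCNC=O | intermediate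
21 | paraformaldehyde (formaldehyde source) | C=O | starting material
22 | N-(chloromethyl) formamide derived from 20 | C/C=C1/C(=O)C[C@@H]2C[C@](C)(O[Si](C)(C)C(C)(C)C)C[C@H](O[Si](C)(C)C(C)(C)C)[C@]12CCCN(CCl)C=O | intermediate
23 | 2-(trimethylsilyloxy)-1-vinylcyclopentene (dienol silane) carrying the N-formyl-N-methyleneiminium triflate | C=CC1=C(O[Si](C)(C)C)C[C@@H]2C[C@](C)(O[Si](C)(C)C(C)(C)C)C[C@H](O[Si](C)(C)C(C)(C)C)[C@]12CCC[N+](=C)C=O.[O-]S(=O)(=O)C(F)(F)F | intermediate
24 | bis-TBS ether of the tricyclic N-formyl azonane enone | O=CN1CC/C=C2/C(=O)C[C@@H]3C[C@](C)(O[Si](C)(C)C(C)(C)C)C[C@H](O[Si](C)(C)C(C)(C)C)[C@]23CCC1 | intermediate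
25 | tricyclic N-formyl azonane enone diol | O=CN1CC/C=C2/C(=O)C[C@@H]3C[C@](C)(O)C[C@H](O)[C@]23CCC1 | intermediate
26 | target diacetate CNP0137427.1 | CC(=O)O[C@H]1C[C@@](C)(OC(C)=O)C[C@H]2CC(=O)/C3=C/CCN(C=O)CCC[C@@]321 | target

**Step count and risks**
Total steps: 14. Longest linear sequence: 14 (from 1).

Steps most likely to fail:

1. Step 12 (Proposed new method). The iminium ion may react intermolecularly (oligomerisation) instead of closing the nine-membered ring, enolisation may go to the ring CH2 and close a bridged isomer, or the iminium may simply hydrolyse back to the formamide. The fallback closes the same ring at the N–CH2 bond by known chemistry; it sets out from 15 and comes back at 24. Mukaiyama aldol addition of 15 to 3-[(4-methoxybenzyl)oxy]propanal (BF3·OEt2) gives the N-disilyl PMB-ether aldol F1, and acidic work-up gives the amino aldol F2. N-Sulfonylation with 2-nitrobenzenesulfonyl chloride gives the N-nosyl aldol F3. Dehydration with Burgess reagent gives the N-nosyl (E)-enone PMB ether F4, with the chain cis to the quaternary carbon. DDQ frees the N-nosyl enone alcohol F5. Fukuyama–Mitsunobu cyclisation (PPh3, DIAD, toluene, high dilution) gives the N-nosyl azonane F6. Thiophenol/K2CO3 gives the secondary-amine azonane F7, and N-formylation with acetic formic anhydride gives 24.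

2. Step 9. The Grignard reagent may deprotonate the enone at a γ-position or add 1,2 instead of forming the quaternary carbon, or attack may come from the wrong face. The fallback uses a small carbon nucleophile under Lewis-acid activation and introduces nitrogen afterwards; it sets out from 12 and comes back at 20. Hosomi–Sakurai conjugate allylation (allyltrimethylsilane, TiCl4, −78 °C) with trapping of the titanium enolate by acetaldehyde gives the allyl aldol F8. Burgess dehydration gives the allyl ethylidene ketone F9. Hydroboration of the terminal alkene with disiamylborane and oxidation with NaBO3 give the 3-hydroxypropyl ethylidene ketone F10. CBr4/PPh3 gives the 3-bromopropyl ethylidene ketone F11. Substitution with sodium diformylamide in DMF gives the N,N-diformylaminopropyl ethylidene ketone F12, and brief K2CO3/MeOH removes one formyl group to give 20.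

3. Step 6. The β-hydroxy ynone 7 may undergo retro-aldol cleavage or 6-endo oxa-Michael cyclisation to a dihydropyranone before hydride transfer, and catalyst control may erode next to the free tertiary alcohol. The fallback sets the carbinol in a C–C bond-forming event instead of an oxidation/reduction pair; it sets out from 4 and comes back at 8. Zinc-mediated catalytic asymmetric alkynylation of 4 with ethynyltrimethylsilane (Me2Zn, the ProPhenol ligand enantiomer that gives the (S)-carbinol, Ph3P=O, toluene, 4 °C) should give 8 directly, so that 6 and 7 are never made; no new compound arises (F0).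

**Further compounds**
F1 | step 12 | N-disilyl aldol with the 3-(4-methoxybenzyloxy)propanal unit | COc1ccc(COCCC(O)C2C(=O)C[C@@H]3C[C@](C)(O[Si](C)(C)C(C)(C)C)C[C@H](O[Si](C)(C)C(C)(C)C)[C@]23CCCN2[Si](C)(C)CC[Si]2(C)C)cc1
F2 | step 12 | amino aldol PMB ether | COc1ccc(COCCC(O)C2C(=O)C[C@@H]3C[C@](C)(O[Si](C)(C)C(C)(C)C)C[C@H](O[Si](C)(C)C(C)(C)C)[C@]23CCCN)cc1
F3 | step 12 | N-nosyl aldol PMB ether | COc1ccc(COCCC(O)C2C(=O)C[C@@H]3C[C@](C)(O[Si](C)(C)C(C)(C)C)C[C@H](O[Si](C)(C)C(C)(C)C)[C@]23CCCNS(=O)(=O)c2ccccc2[N+](=O)[O-])cc1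
F4 | step 12 | N-nosyl (E)-enone PMB ether | COc1ccc(COCC/C=C2/C(=O)C[C@@H]3C[C@](C)(O[Si](C)(C)C(C)(C)C)C[C@H](O[Si](C)(C)C(C)(C)C)[C@]23CCCNS(=O)(=O)c2ccccc2[N+](=O)[O-])cc1
F5 | step 12 | N-nosyl (E)-enone primary alcohol | OCC/C=C1/C(=O)C[C@@H]2C[C@](C)(O[Si](C)(C)C(C)(C)C)C[C@H](O[Si](C)(C)C(C)(C)C)[C@]12CCCNS(=O)(=O)c1ccccc1[N+](=O)[O-]
F6 | step 12 | N-nosyl azonane enone (bis-TBS) | O=S(=O)(c1ccccc1[N+](=O)[O-])N1CC/C=C2/C(=O)C[C@@H]3C[C@](C)(O[Si](C)(C)C(C)(C)C)C[C@H](O[Si](C)(C)C(C)(C)C)[C@]23CCC1
F7 | step 12 | secondary-amine azonane enone (bis-TBS) | N1CC/C=C2/C(=O)C[C@@H]3C[C@](C)(O[Si](C)(C)C(C)(C)C)C[C@H](O[Si](C)(C)C(C)(C)C)[C@]23CCC1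
F8 | step 9 | angular allyl aldol | CC(O)C1C(=O)C[C@@H]2C[C@](C)(O[Si](C)(C)C(C)(C)C)C[C@H](O[Si](C)(C)C(C)(C)C)[C@]12CC=C
F9 | step 9 | angular allyl ethylidene ketone | C/C=C1/C(=O)C[C@@H]2C[C@](C)(O[Si](C)(C)C(C)(C)C)C[C@H](O[Si](C)(C)C(C)(C)C)[C@]12CC=C
F10 | step 9 | 3-hydroxypropyl ethylidene ketone | C/C=C1/C(=O)C[C@@H]2C[C@](C)(O[Si](C)(C)C(C)(C)C)C[C@H](O[Si](C)(C)C(C)(C)C)[C@]12CCCO
F11 | step 9 | 3-bromopropyl ethylidene ketone | C/C=C1/C(=O)C[C@@H]2C[C@](C)(O[Si](C)(C)C(C)(C)C)C[C@H](O[Si](C)(C)C(C)(C)C)[C@]12CCCBr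
F12 | step 9 | N,N-diformylaminopropyl ethylidene ketone | C/C=C1/C(=O)C[C@@H]2C[C@](C)(O[Si](C)(C)C(C)(C)C)C[C@H](O[Si](C)(C)C(C)(C)C)[C@]12CCCN(C=O)C=O
F0 | step 6 | none | none
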